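## Structural features

The target consists of two rings joined by one methylene: ring A, a fully substituted benzene of the acylphloroglucinol type, and ring B, a 6-ethyl-4-hydroxy-5-methyl-2H-pyran-2-one. The bridge links C1 of ring A to C3 of ring B. Ring A carries, in order, the bridge carbon (C1), OH (C2), a 3-methylbut-2-enyl group (C3), OH (C4), a 2-methylpropanoyl group (C5) and OMe (C6). All six positions differ, and only one of the three ring oxygens is methylated. There is no stereocentre and no stereogenic double bond, so every problem is one of regiochemistry and chemoselectivity. The fragile parts are: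

- the trisubstituted alkene flanked by two phenols, which closes to a chroman under acid and is lost under hydrogenation;
- the 4-hydroxypyranone, a lactone that alkoxides open and that is nucleophilic at C3;
- the electron-rich phenols and the diaryl-type methylene bridge, which can be unmade under forcing acid or base.

The real difficulty is the ketone at C5, which must sit between a free hydroxyl and the methyl ether. Electrophilic acylation of a 5-methoxyresorcinol has several competing sites. After that, C1 and C3 must be told apart for two different carbon substituents. The key step exploits the C4–O and C5–C(=O) bonds next to C6–OMe: an ortho-hydroxy ketone beside a methoxy group is what a carboxylic acid leaves when it inserts into a 3-methoxyaryne whose triple bond lies between C4 and C5. The oxygen at C2 is a spectator in that step and can carry an allyl group that is later moved to C3.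

## Logic of the disconnections

22 is cut at both C–C bonds of the bridging methylene (C1 of ring A–CH2 and CH2–C3 of ring B), giving 15, 19 and a one-carbon bis-electrophile. Both carbons are the nucleophilic positions of their rings, and C1 is the only unsubstituted carbon left in 15. The cut divides the molecule into two halves of similar size. The forward step must favour the cross-coupling over the two homo-couplings under conditions mild enough for the prenyl alkene, which is why it is staged through 20 and 21.

19 is cut at C4–C5 and O1–C2 of ring B, giving 17 and 18; 17 comes from 16. A 1,3-bis-acylating agent and an enol ether map directly onto the pyranone. Because 16 is symmetrical, ethyl must end at C6 and methyl at C5. The demand is C-acylation before O-acylation.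

15 is cut at the C=C bond of the prenyl group, giving 13 and 14. This reduces the C3 side chain to an allyl group, which a sigmatropic shift can deliver. The forward metathesis must tolerate free phenols and an aryl ketone.

13 is cut at the C3–CH2 bond and the allyl group is reconnected to the oxygen at C2, giving 12. The protecting group of the key step thus becomes the side chain, so no deprotection and no intermolecular C-alkylation of an ambident phenoxide is needed. The forward Claisen rearrangement must go to C3 and not to C1; the hydrogen bond between the C4 hydroxyl and the ketone is relied on for that.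

12 is cut at C4–O and at C5–C(=O), giving 8 and 9. This is the key disconnection: it removes the hindered ketone and its neighbouring hydroxyl in one operation and leaves a benzene with three oxygens and one silyl/triflate pair. The forward step must add oxygen at C4 and not at C5, must transfer the acyl group faster than the aryl anion is protonated, and needs a spectator group at the C2 oxygen that survives fluoride at high temperature.

8 is cut at the O–allyl bond, giving 6 and 7. The etherification must not trigger the silyl triflate, so neutral conditions are required.

6 is cut at C–Si (silicon returned to the neighbouring oxygen) and at O–S, giving 3, which comes from 2 and then 1 by removal of the silyl groups and of bromine. The bromine position defines the aryne position. The two hydroxyls of 2 are distinguished because only one is ortho to bromine. The demand is a single bromination between OH and OMe.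

## Other disconnections considered

Alternative 1: Ring B is cut at C4–C5 and O1–C2 with the bridge already attached. In the forward step the malonyl dichloride A1 would acylate the enol silane A2 (identical with 17) first on carbon and then on oxygen, giving the diacetate A3, which is then deacetylated.
- In its favour: the bridge is never formed between two nucleophiles, so homo-coupling cannot occur. On this point it is better than the chosen plan. Ring B is built by the same reaction type as in the chosen plan, so on that point the two are equal.
- Against it: A1 is a benzylmalonyl dichloride carrying an enolisable ketone, two aryl esters and an acid-sensitive prenyl group, and its formation and use liberate HCl next to that alkene. Its preparation still needs a one-carbon functionalisation at C1 of a fully substituted ring A.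
- Comparison: it leaves the substitution pattern of ring A unsolved and adds protection, malonate and deprotection steps. It is a longer answer to a problem the chosen plan meets in one step.

Alternative 2: Ring A is cut at C3–C4 and traced back to the pyranone A4. In the forward step a methoxide base in its parent alcohol would open the lactone, and the carbanion next to the former C6 would close onto the new ester (Claisen condensation), giving A5 (identical with 15).
- In its favour: the methyl ether is fixed by construction, the prenyl group is already in place, and no phenol has to be differentiated. On step count to this common intermediate it is the better plan on paper, and on placement of the methyl ether it is the equal of the chosen plan.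
- Against it: the same carbanion can close on the isobutyryl ketone instead (aldol mode, also six-membered), which would give a different arene. Methoxide can also attack the vinylogous ester positions. A4 itself needs C3 acylation, side-chain alkylation and selective O-methylation of a pyranone.
- Comparison: the outcome depends on a choice between two ring closures that the substrate does not clearly decide, whereas the aryne route decides its regiochemistry by a well-understood substituent effect.

Alternative 3: Ring A is cut at C2–C3, C4–C5 and C1–C2. In the forward step the cyclobutenone A6 and the siloxyalkyne A7 would be heated to give A8 by 4π opening, [2+2] addition, a second 4π opening and 6π closure.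
- In its favour: the bridge, the prenyl group and three differentiated oxygens are assembled in one convergent step with full regiocontrol. On bridge formation and on oxygen differentiation it is better than the chosen plan.
- Against it: C5 of A8 still bears hydrogen, so the isobutyryl group must be added last by Friedel–Crafts or Fries chemistry on a ring that carries a prenyl group beside a phenol. That is the hindered ketone which the chosen plan makes first and without Lewis acid. A6 requires alkylation of a 3-alkoxycyclobutenone at C4 and may isomerise, and A7 needs ynolate chemistry.
- Comparison: it is more elegant for the carbon framework, but longer and weakest where the chosen plan is strongest.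

Key step: step 5

Remark on the chemistry: the target has no stereocentre, and the structures of the key-step pair were checked atom by atom and needed no correction. The oxygen at C2 of ring A is carried through the key step as an allyl ether; the skeleton, the aryne and the two bonds formed are unchanged. A benzyl ether would serve the key step equally but would need hydrogenolysis followed by an unselective direct prenylation, whereas the allyl group can be moved to C3 by a Claisen rearrangement.

## Route

Step 1
Reactants: 1 5-methoxybenzene-1,3-diol
Product: 2 4-bromo-5-methoxybenzene-1,3-diol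
Conditions: NBS (1.0 equiv), THF, −78 → 0 °C
Reagents that add atoms: N-bromosuccinimide, O=C1CCC(=O)N1Br
Why: Electrophilic aromatic bromination; the two equivalent carbons between OH and OMe are each ortho to one hydroxyl and para to the other, whereas the carbon between the hydroxyls is only ortho to both, so one equivalent of NBS at low temperature should place a single bromine between OH and OMe.

Step 2
Reactants: 2 4-bromo-5-methoxybenzene-1,3-diol
Product: 3 [(4-bromo-5-methoxy-1,3-phenylene)bis(oxy)]bis(trimethylsilane)
Conditions: HMDS, THF, 70 °C; volatiles removed
Reagents that add atoms: hexamethyldisilazane, C[Si](C)(C)N[Si](C)(C)C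
Why: Exhaustive O-silylation of both phenols; the silyl ether ortho to bromine is the silyl donor of the next step and the remote one is a temporary mask.

Step 3
Reactants: 3 [(4-bromo-5-methoxy-1,3-phenylene)bis(oxy)]bis(trimethylsilane)
Product: 6 5-hydroxy-3-methoxy-2-(trimethylsilyl)phenyl trifluoromethanesulfonate, via lithium 2-silylphenoxide 4 (not isolated), via aryl silyl ether triflate 5 (not isolated)
Conditions: n-BuLi, THF, −100 → −78 °C; Tf2O, −100 °C → rt; then MeOH, AcOH (cat.), rt
Reagents that add atoms: trifluoromethanesulfonic anhydride, O=S(=O)(OS(=O)(=O)C(F)(F)F)C(F)(F)F
Why: Bromine–lithium exchange followed by retro-Brook (1,3 O→C) silyl migration from the only neighbouring silyl ether gives the ortho-silyl phenoxide, which Tf2O traps; the remote aryl silyl ether is cleaved in the methanolic work-up, so the two oxygens of 2 are distinguished without a separate protection step.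

Step 4
Reactants: 6 5-hydroxy-3-methoxy-2-(trimethylsilyl)phenyl trifluoromethanesulfonate; 7 prop-2-en-1-ol
Product: 8 3-methoxy-5-(prop-2-en-1-yloxy)-2-(trimethylsilyl)phenyl trifluoromethanesulfonate
Conditions: PPh3, DIAD, THF, 0 °C → rt
Reagents that add atoms: none
Why: Mitsunobu etherification of an unhindered phenol under neutral conditions, chosen so that no fluoride, alkoxide or carbonate base meets the silyl triflate.

Step 5
Reactants: 8 3-methoxy-5-(prop-2-en-1-yloxy)-2-(trimethylsilyl)phenyl trifluoromethanesulfonate; 9 2-methylpropanoic acid
Product: 12 1-[2-hydroxy-6-methoxy-4-(prop-2-en-1-yloxy)phenyl]-2-methylpropan-1-one, via 3-methoxy-5-allyloxybenzyne 10 (not isolated), via benzoxetane alkoxide 11 (not isolated)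
Conditions: CsF, THF, 125 °C, sealed tube
Reagents that add atoms: none
Why: Fluoride attacks silicon of 8 and triflate leaves from the neighbouring carbon, giving aryne 10 with its triple bond between C4 and C5 of ring A. The carboxylate of 9 adds through oxygen to C4, the aryne carbon remote from the methoxy group, so that the aryl anion develops at C5, where the adjacent C6–OMe stabilises it inductively; the allyloxy group at C2 is too remote to override this. The C5 anion then adds to the ester carbonyl in a 4-exo-trig closure to the four-membered alkoxide 11, which opens by C–O cleavage to the chelated ortho-acyl phenoxide, so no ring persists and two skeletal bonds (C4–O and C5–C(=O)) are made. The closest known reaction type is the insertion of arynes into the C–O bond of carboxylic acids to give ortho-hydroxyaryl ketones, which is favoured over simple O-arylation at high temperature in an aprotic ether. No stereocentre is formed. The step needs oxygen attack at C4 and not C5 (secured by the C6 methoxy group), acyl transfer faster than protonation of the aryl anion (secured by heat, a dry aprotic medium and the proximity of the ester carbonyl) and an inert allyl ether (an unactivated alkene competes poorly with carboxylate for the aryne).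

Step 6
Reactants: 12 1-[2-hydroxy-6-methoxy-4-(prop-2-en-1-yloxy)phenyl]-2-methylpropan-1-one
Product: 13 1-[2,4-dihydroxy-6-methoxy-3-(prop-2-en-1-yl)phenyl]-2-methylpropan-1-one
Conditions: PhNEt2, 200 °C
Reagents that add atoms: none
Why: Aromatic Claisen rearrangement ([3,3] shift then tautomerisation); the hydrogen bond between the C4 hydroxyl and the ketone fixes the C2–C3 bond of ring A as the more double-bond-like one, which should direct the allyl group to C3 and not to C1.

Step 7
Reactants: 13 1-[2,4-dihydroxy-6-methoxy-3-(prop-2-en-1-yl)phenyl]-2-methylpropan-1-one; 14 2-methylbut-2-ene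
Product: 15 1-[2,4-dihydroxy-6-methoxy-3-(3-methylbut-2-en-1-yl)phenyl]-2-methylpropan-1-one
Conditions: second-generation Grubbs catalyst (H2IMes)(PCy3)Cl2Ru=CHPh (5 mol %), 14 (excess), CH2Cl2, 40 °C
Reagents that add atoms: none
Why: Olefin cross-metathesis of the terminal allyl group with excess 14 exchanges =CH2 for =CMe2; ruthenium alkylidenes of this type tolerate free phenols and aryl ketones, and propene leaves as a gas.

Step 8
Reactants: 16 pentan-3-one
Product: 17 trimethyl(pent-2-en-3-yloxy)silane (E/Z mixture, geometry of no consequence)
Conditions: TMSOTf, Et3N, CH2Cl2, 0 °C
Reagents that add atoms: trimethylsilyl trifluoromethanesulfonate, C[Si](C)(C)OS(=O)(=O)C(F)(F)F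
Why: Soft enolisation and O-silylation of a symmetrical ketone; only one constitutional enol ether can form.

Step 9
Reactants: 17 trimethyl(pent-2-en-3-yloxy)silane; 18 propanedioyl dichloride
Product: 19 6-ethyl-4-hydroxy-5-methyl-2H-pyran-2-one
Conditions: Et2O, −78 °C → rt
Reagents that add atoms: none
Why: C-acylation of the silyl enol ether by one acid chloride of 18, then O-acylation of the enolised ethyl ketone by the other, closes the 4-hydroxypyran-2-one; ethyl ends at C6 and methyl at C5 because the ketone is symmetrical.

Step 10
Reactants: 19 6-ethyl-4-hydroxy-5-methyl-2H-pyran-2-one; 15 1-[2,4-dihydroxy-6-methoxy-3-(3-methylbut-2-en-1-yl)phenyl]-2-methylpropan-1-one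
Product: 22 3-{[2,4-dihydroxy-6-methoxy-3-(3-methylbut-2-en-1-yl)-5-(2-methylpropanoyl)phenyl]methyl}-6-ethyl-4-hydroxy-5-methyl-2H-pyran-2-one, via Mannich base 20 (not isolated), via methylidene pyrandione 21 (not isolated)
Conditions: Me2N=CH2+ I− (1.0 equiv), MeCN, 0 °C → rt; then 15, 60 °C
Reagents that add atoms: N,N-dimethylmethyleneiminium iodide, C=[N+](C)C.[I-]
Why: Mannich aminomethylation of the acidic C3 of 19, loss of dimethylamine to the exocyclic enone 21, and Friedel–Crafts-type conjugate addition of 15; the position between the C2 hydroxyl and the C6 methoxy group is the only unsubstituted carbon of ring A, so the arene regiochemistry cannot vary, and 19 is converted fully into 20 before 15 is added in order to suppress homo-coupling.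

## Compound list

1 | 5-methoxybenzene-1,3-diol | COc1cc(O)cc(O)c1 | starting material
2 | 4-bromo-5-methoxybenzene-1,3-diol | COc1cc(O)cc(O)c1Br | intermediate
3 | [(4-bromo-5-methoxy-1,3-phenylene)bis(oxy)]bis(trimethylsilane) | COc1cc(O[Si](C)(C)C)cc(O[Si](C)(C)C)c1Br | intermediate
4 | lithium 3-methoxy-2-(trimethylsilyl)-5-[(trimethylsilyl)oxy]phenolate | COc1cc(O[Si](C)(C)C)cc([O-])c1[Si](C)(C)C.[Li+] | intermediate (not isolated)
5 | 3-methoxy-2-(trimethylsilyl)-5-[(trimethylsilyl)oxy]phenyl trifluoromethanesulfonate | COc1cc(O[Si](C)(C)C)cc(OS(=O)(=O)C(F)(F)F)c1[Si](C)(C)C | intermediate (not isolated)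
6 | 5-hydroxy-3-methoxy-2-(trimethylsilyl)phenyl trifluoromethanesulfonate | COc1cc(O)cc(OS(=O)(=O)C(F)(F)F)c1[Si](C)(C)C | intermediate
7 | prop-2-en-1-ol | C=CCO | starting material
8 | 3-methoxy-5-(prop-2-en-1-yloxy)-2-(trimethylsilyl)phenyl trifluoromethanesulfonate | COc1cc(OCC=C)cc(OS(=O)(=O)C(F)(F)F)c1[Si](C)(C)C | intermediate
9 | 2-methylpropanoic acid | CC(C)C(=O)O | starting material
10 | 3-methoxy-5-(prop-2-en-1-yloxy)benzyne (1,2-didehydro-3-methoxy-5-(prop-2-en-1-yloxy)benzene) | COC1=CC(OCC=C)=CC#C1 | intermediate (not isolated)
11 | caesium 2-methoxy-8-(propan-2-yl)-4-(prop-2-en-1-yloxy)-7-oxabicyclo[4.2.0]octa-1,3,5-trien-8-olate | CC(C)C1([O-])Oc2cc(OCC=C)cc(OC)c21.[Cs+] | intermediate (not isolated)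
12 | 1-[2-hydroxy-6-methoxy-4-(prop-2-en-1-yloxy)phenyl]-2-methylpropan-1-one | CC(C)C(=O)c1c(O)cc(OCC=C)cc1OC | intermediate
13 | 1-[2,4-dihydroxy-6-methoxy-3-(prop-2-en-1-yl)phenyl]-2-methylpropan-1-one | CC(C)C(=O)c1c(O)c(CC=C)c(O)cc1OC | intermediate
14 | 2-methylbut-2-ene | CC=C(C)C | starting material
15 | 1-[2,4-dihydroxy-6-methoxy-3-(3-methylbut-2-en-1-yl)phenyl]-2-methylpropan-1-one | CC(C)C(=O)c1c(O)c(CC=C(C)C)c(O)cc1OC | intermediate
16 | pentan-3-one | CCC(=O)CC | starting material
17 | trimethyl(pent-2-en-3-yloxy)silane (E/Z mixture) | CC=C(CC)O[Si](C)(C)C | intermediate
18 | propanedioyl dichloride | O=C(Cl)CC(=O)Cl | starting material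
19 | 6-ethyl-4-hydroxy-5-methyl-2H-pyran-2-one | CCc1oc(=O)cc(O)c1C | intermediate
20 | 3-[(dimethylamino)methyl]-6-ethyl-4-hydroxy-5-methyl-2H-pyran-2-one | CCc1oc(=O)c(CN(C)C)c(O)c1C | intermediate (not isolated)
21 | 6-ethyl-5-methyl-3-methylidene-2H-pyran-2,4(3H)-dione | CCC1=C(C)C(=O)C(=C)C(=O)O1 | intermediate (not isolated)
22 | 3-{[2,4-dihydroxy-6-methoxy-3-(3-methylbut-2-en-1-yl)-5-(2-methylpropanoyl)phenyl]methyl}-6-ethyl-4-hydroxy-5-methyl-2H-pyran-2-one | CCc1oc(=O)c(Cc2c(O)c(CC=C(C)C)c(O)c(C(=O)C(C)C)c2OC)c(O)c1C | target

## Step count and least certain steps

Total: 10 steps. Longest linear sequence: 8 steps (steps 1 to 7 and step 10). The pyranone branch (steps 8 and 9) is 2 steps.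

Step 5 (key step). Three things can go wrong. The aryl anion may be protonated before it reaches the ester carbonyl, which stops at O-arylation. The product phenoxide may be arylated a second time. The aryne may be consumed by an ene-type reaction with the allyl group of a second molecule. The fallback abandons the aryne and sets out from 1 and 9. A BF3·OEt2-mediated Nencki (Friedel–Crafts) C-acylation at 80–90 °C should give 1-(2,4-dihydroxy-6-methoxyphenyl)-2-methylpropan-1-one F1; acylation between the two hydroxyls also occurs, so a separation of isomers is accepted. Selective O-allylation of the non-chelated hydroxyl (3-bromoprop-1-ene, K2CO3, acetone) then returns to the route at 12.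

Step 10. Homo-coupling can compete if the Mannich base reverts and 21 meets free 19. Capture of 21 by the prenyl alkene in a hetero-Diels–Alder sense and O-alkylation of a phenol are further risks. The fallback sets out from 15 and changes the polarity of the union. Magnesium-mediated ortho-formylation (MgCl2, Et3N, paraformaldehyde, MeCN, reflux) at the only free ring carbon should give 2,4-dihydroxy-6-methoxy-3-(3-methylbut-2-en-1-yl)-5-(2-methylpropanoyl)benzaldehyde F2. A three-component reductive alkylation of 19 with F2 (Hantzsch ester, L-proline cat., CH2Cl2/EtOH, rt; Knoevenagel condensation followed by conjugate hydride transfer) then comes back to the route at 22.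

Step 6. The allyl group may migrate to C1 if chelation control weakens at 200 °C, and the ortho-allyl phenol may cyclise further. The fallback sets out from 12. Deallylation with Pd(PPh3)4 and morpholine in THF gives the diol F1 already described under step 5. Direct C-prenylation of its dianion with 1-bromo-3-methylbut-2-ene in aqueous KOH at 0 °C, where the carbon between the two phenoxide oxygens is the most nucleophilic, returns to the route at 15, bypassing 13 and step 7. An isomer separation is again accepted.

Step 1. Over-bromination of a very electron-rich ring and attack between the two hydroxyls can erode the yield of the single isomer needed. The fallback sets out from 1. Bis-silylation (i-Pr3SiCl, imidazole, DMF) gives [(5-methoxy-1,3-phenylene)bis(oxy)]bis[tri(propan-2-yl)silane] F3. Bromination with NBS in MeCN, now steered by the two bulky silyloxy groups away from the carbon between them, gives [(4-bromo-5-methoxy-1,3-phenylene)bis(oxy)]bis[tri(propan-2-yl)silane] F4. Desilylation (Bu4NF, AcOH, THF) comes back to the route at 2.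

## Further compounds

F1 | step 5 | 1-(2,4-dihydroxy-6-methoxyphenyl)-2-methylpropan-1-one | CC(C)C(=O)c1c(O)cc(O)cc1OC
F2 | step 10 | 2,4-dihydroxy-6-methoxy-3-(3-methylbut-2-en-1-yl)-5-(2-methylpropanoyl)benzaldehyde | O=Cc1c(O)c(CC=C(C)C)c(O)c(C(=O)C(C)C)c1OC
F3 | step 1 | [(5-methoxy-1,3-phenylene)bis(oxy)]bis[tri(propan-2-yl)silane] | COc1cc(O[Si](C(C)C)(C(C)C)C(C)C)cc(O[Si](C(C)C)(C(C)C)C(C)C)c1
F4 | step 1 | [(4-bromo-5-methoxy-1,3-phenylene)bis(oxy)]bis[tri(propan-2-yl)silane] | COc1cc(O[Si](C(C)C)(C(C)C)C(C)C)cc(O[Si](C(C)C)(C(C)C)C(C)C)c1Br
A1 | alternative 1 | 2-{[2,4-bis(acetyloxy)-6-methoxy-3-(3-methylbut-2-en-1-yl)-5-(2-methylpropanoyl)phenyl]methyl}propanedioyl dichloride | O=C(Cl)C(Cc1c(OC(C)=O)c(CC=C(C)C)c(OC(C)=O)c(C(=O)C(C)C)c1OC)C(=O)Cl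
A2 | alternative 1 | trimethyl(pent-2-en-3-yloxy)silane | CC=C(CC)O[Si](C)(C)C
A3 | alternative 1 | 4-[(6-ethyl-4-hydroxy-5-methyl-2-oxo-2H-pyran-3-yl)methyl]-5-methoxy-2-(3-methylbut-2-en-1-yl)-6-(2-methylpropanoyl)-1,3-phenylene diacetate | CCc1oc(=O)c(Cc2c(OC(C)=O)c(CC=C(C)C)c(OC(C)=O)c(C(=O)C(C)C)c2OC)c(O)c1C
A4 | alternative 2 | 4-methoxy-6-(4-methylpent-3-en-1-yl)-3-(2-methylpropanoyl)-2H-pyran-2-one | COc1cc(CCC=C(C)C)oc(=O)c1C(=O)C(C)C
A5 | alternative 2 | 1-[2,4-dihydroxy-6-methoxy-3-(3-methylbut-2-en-1-yl)phenyl]-2-methylpropan-1-one | CC(C)C(=O)c1c(O)c(CC=C(C)C)c(O)cc1OC
A6 | alternative 3 | 6-ethyl-3-[(2-methoxy-4-oxocyclobut-2-en-1-yl)methyl]-4-(methoxymethoxy)-5-methyl-2H-pyran-2-one | CCc1oc(=O)c(CC2C(=O)C=C2OC)c(OCOC)c1C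
A7 | alternative 3 | [(5-methylhex-4-en-1-yn-1-yl)oxy]tri(propan-2-yl)silane | CC(C)=CCC#CO[Si](C(C)C)(C(C)C)C(C)C
A8 | alternative 3 | 6-ethyl-3-{[2-hydroxy-6-methoxy-3-(3-methylbut-2-en-1-yl)-4-{[tri(propan-2-yl)silyl]oxy}phenyl]methyl}-4-(methoxymethoxy)-5-methyl-2H-pyran-2-one | CCc1oc(=O)c(Cc2c(O)c(CC=C(C)C)c(O[Si](C(C)C)(C(C)C)C(C)C)cc2OC)c(OCOC)c1C
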